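## Retrosynthetic overview

1. Target ⇐ LiAlH4 reduction (CHO → CH2OH, both acetates removed) of the all-trans 2,5-diaryl-4-formyl oxolane; the oxolane is the only ring the route has to make.
2. Oxolane ⇐ one-pot acetalisation / Prins cyclisation / pinacol-type 1,2-shift (a six-membered oxanyl cation contracts to the oxolane), then C5 epimerisation, from an (E)-allylic anti-1,2-diol and 4-acetoxy-3,5-dimethoxybenzaldehyde.
3. (E)-Allylic diol ⇐ cross-metathesis of a vinyl anti-diol with cis-1,4-diacetoxybut-2-ene; vinyl diol ⇐ asymmetric γ-borylallylboration/oxidation of 3,4,5-trimethoxybenzaldehyde.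
4. Both aldehydes ⇐ syringaldehyde ⇐ 3,5-dibromo-4-hydroxybenzaldehyde ⇐ p-cresol.
5. Ring order: dioxolane (transient) → oxane cation (transient) → oxolane.

Assumption: pinacol on boron and acetyl on oxygen are treated as protecting groups, so the commercial pinacol ester of allenylboronic acid and the commercial diacetate of cis-but-2-ene-1,4-diol are used as such.

Oxolane numbering used below: O1, C2 = carbon bearing the 4-oxygenated 3,5-dimethoxyphenyl ring, C3, C4, C5 = carbon bearing the 3,4,5-trimethoxyphenyl ring.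

## Route

Step 1
Reactants: 1 p-cresol
Product: 4 3,5-dibromo-4-hydroxybenzaldehyde, via 2,6-dibromo-4-methylphenol 2 (not isolated), via 2,6-dibromo-4-(dibromomethyl)phenol 3 (not isolated)
Conditions: Br2 (2.0 equiv), o-dichlorobenzene, 35 °C; then Br2 (2.1 equiv), 155 °C; then H2O, 110 °C
Reagents that add atoms: bromine, BrBr; water, O
Why: Electrophilic aromatic bromination ortho to the hydroxyl, side-chain bromination of the para-methyl group to the benzal bromide and hydrolysis of the gem-dibromide give the aldehyde in one pot, as in the industrial process for this compound, with no stereocentre involved.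

Step 2
Reactants: 4 3,5-dibromo-4-hydroxybenzaldehyde
Product: 5 4-hydroxy-3,5-dimethoxybenzaldehyde (syringaldehyde)
Conditions: NaOMe (5 equiv), CuCl (10 mol %), DMF–MeOH, 115 °C; then aq. HCl
Reagents that add atoms: sodium methoxide, C[O-].[Na+]
Why: Copper-catalysed Ullmann-type methoxylation replaces both aryl bromides, the standard industrial entry to syringaldehyde, with no stereocentre involved.

Step 3
Reactants: 5 4-hydroxy-3,5-dimethoxybenzaldehyde
Product: 6 3,4,5-trimethoxybenzaldehyde
Conditions: MeI (1.5 equiv), K2CO3, DMF, 50 °C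
Reagents that add atoms: iodomethane, CI
Why: Williamson O-methylation of the phenoxide is clean because the aldehyde has no enolisable position.

Step 4
Reactants: 5 4-hydroxy-3,5-dimethoxybenzaldehyde
Product: 7 4-formyl-2,6-dimethoxyphenyl acetate
Conditions: Ac2O, pyridine, DMAP (5 mol %), CH2Cl2, 0 → 23 °C
Reagents that add atoms: acetic anhydride, CC(=O)OC(C)=O
Why: DMAP-catalysed O-acetylation masks the phenol, makes this ring the poorer cation-stabiliser (so C2 stays fixed later) and is removed by the final hydride step without an extra operation.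

Step 5
Reactants: 6 3,4,5-trimethoxybenzaldehyde; 8 allenylboronic acid pinacol ester
Product: 11 (1R,2S)-1-(3,4,5-trimethoxyphenyl)but-3-ene-1,2-diol, via E-borylallyl(diisopinocampheyl)borane 9 (not isolated), via borinate adduct 10 (not isolated)
Conditions: (−)-Ipc2BH (from (+)-α-pinene), Et2O, 0 °C, 2 h; then 6 (0.9 equiv), −78 °C, 3 h; then NaOH, H2O2, THF–H2O, 0 → 23 °C
Reagents that add atoms: hydrogen peroxide, OO
Why: Hydroboration of the allene at its unsubstituted terminus gives the E γ-borylallylborane 9, which adds to the Si face of 6 through a chair Zimmerman–Traxler transition state (Brown allylboration) to set C1 as S with the C–B bond anti, and oxidation of that C–B bond with retention gives the anti diol.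

Step 6
Reactants: 11 (1R,2S)-1-(3,4,5-trimethoxyphenyl)but-3-ene-1,2-diol; 12 cis-1,4-diacetoxybut-2-ene
Product: 13 (2E,4S,5R)-4,5-dihydroxy-5-(3,4,5-trimethoxyphenyl)pent-2-en-1-yl acetate
Conditions: 12 (3 equiv), second-generation Hoveyda–Grubbs catalyst RuCl2(=CH-C6H4-2-OiPr)(H2IMes) (5 mol %), CH2Cl2, 40 °C
Reagents that add atoms: none
Why: Olefin cross-metathesis of the terminal vinyl group with an excess of the symmetrical internal olefin gives the thermodynamically favoured E allylic acetate and leaves both carbinol stereocentres untouched.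

Step 7
Reactants: 13 (2E,4S,5R)-4,5-dihydroxy-5-(3,4,5-trimethoxyphenyl)pent-2-en-1-yl acetate; 7 4-formyl-2,6-dimethoxyphenyl acetate
Product: 16 [(2R,3S,4R,5R)-2-(4-acetoxy-3,5-dimethoxyphenyl)-4-formyl-5-(3,4,5-trimethoxyphenyl)oxolan-3-yl]methyl acetate, via diaryl dioxolane 14 (not isolated), via 5-epi aldehyde 15 (not isolated)
Conditions: 7 (1.1 equiv), BF3·OEt2 (3 equiv), CH2Cl2, −40 → −20 °C, 4 h; then 0 → 23 °C, 6 h
Reagents that add atoms: none
Why: Proposed new method: acid condensation gives dioxolane 14, BF3 opens it at the allylic oxygen to the aryl-stabilised oxocarbenium ion, the E alkene adds through a chair with both aryl groups, the acetoxymethyl group and the O–BF3 group equatorial to give an oxan-4-yl cation, and the ring C–C bond to the aryl-bearing carbon then shifts to the cationic carbon (pinacol-type 1,2-shift, six-membered ring contracts to the oxolane, the carbinol carbon becomes the formyl group), which sets C2 (R) and C3 (S) trans in the sense dictated by C5 and C4 trans to C3 to give 15 (4,5-cis), after which warming lets the trimethoxybenzylic C5–O (or C4–C5) bond ionise reversibly so that C5 settles trans to C4 in all-trans 16; the closest known reaction types are the pinacol-terminated Prins cyclisation of allylic diol acetals to 3-acyl oxolanes (Overman) and the Lewis-acid equilibration of 2-aryl-3-formyl oxolanes to the trans isomers, neither shown for a diaryl acetal whose disubstituted alkene carries an allylic acetoxy group and delivers an aldehyde.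

Step 8
Reactants: 16 [(2R,3S,4R,5R)-2-(4-acetoxy-3,5-dimethoxyphenyl)-4-formyl-5-(3,4,5-trimethoxyphenyl)oxolan-3-yl]methyl acetate
Product: 17 [(2R,3S,4S,5R)-2-(4-hydroxy-3,5-dimethoxyphenyl)-5-(3,4,5-trimethoxyphenyl)oxolane-3,4-diyl]dimethanol
Conditions: LiAlH4 (4 equiv), THF, 0 °C, 1 h; then EtOAc, aq. NH4Cl
Reagents that add atoms: none
Why: Hydride reduction of the aldehyde and reductive cleavage of the alkyl and aryl acetates occur in one operation, the aldehyde being reduced faster than it can enolise, so all four stereocentres are carried through unchanged.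

## Compound list

1 | p-cresol | Cc1ccc(O)cc1 | starting material
2 | 2,6-dibromo-4-methylphenol | Cc1cc(Br)c(O)c(Br)c1 | intermediate
3 | 2,6-dibromo-4-(dibromomethyl)phenol | BrC(Br)c1cc(Br)c(O)c(Br)c1 | intermediate
4 | 3,5-dibromo-4-hydroxybenzaldehyde | O=Cc1cc(Br)c(O)c(Br)c1 | intermediate
5 | 4-hydroxy-3,5-dimethoxybenzaldehyde (syringaldehyde) | COc1cc(C=O)cc(OC)c1O | intermediate
6 | 3,4,5-trimethoxybenzaldehyde | COc1cc(C=O)cc(OC)c1OC | intermediate
7 | 4-formyl-2,6-dimethoxyphenyl acetate | COc1cc(C=O)cc(OC)c1OC(C)=O | intermediate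
8 | allenylboronic acid pinacol ester | C=C=CB1OC(C)(C)C(C)(C)O1 | starting material
9 | (E)-[3-(pinacolboryl)prop-2-en-1-yl]bis(isopinocampheyl)borane, Ipc groups from (+)-α-pinene | CC1(C)OB(/C=C/CB([C@H]2[C@H](C)[C@H]3C[C@@H](C2)C3(C)C)[C@H]2[C@H](C)[C@H]3C[C@@H](C2)C3(C)C)OC1(C)C | intermediate
10 | [(1S,2S)-2-(pinacolboryl)-1-(3,4,5-trimethoxyphenyl)but-3-en-1-yl] bis(isopinocampheyl)borinate (anti adduct) | B([C@H]2[C@H](C)[C@H]3C[C@@H](C2)C3(C)C)([C@H]2[C@H](C)[C@H]3C[C@@H](C2)C3(C)C)O[C@H](c2cc(OC)c(OC)c(OC)c2)[C@@H](B2OC(C)(C)C(C)(C)O2)C=C | intermediate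
11 | (1R,2S)-1-(3,4,5-trimethoxyphenyl)but-3-ene-1,2-diol | O[C@H](c1cc(OC)c(OC)c(OC)c1)[C@@H](O)C=C | intermediate
12 | cis-1,4-diacetoxybut-2-ene | CC(=O)OC/C=C\COC(C)=O | starting material
13 | (2E,4S,5R)-4,5-dihydroxy-5-(3,4,5-trimethoxyphenyl)pent-2-en-1-yl acetate | O[C@H](c1cc(OC)c(OC)c(OC)c1)[C@@H](O)/C=C/COC(C)=O | intermediate
14 | (4S,5R)-2-(4-acetoxy-3,5-dimethoxyphenyl)-4-[(E)-3-acetoxyprop-1-en-1-yl]-5-(3,4,5-trimethoxyphenyl)-1,3-dioxolane (both C2 epimers; C2 becomes the oxocarbenium carbon) | CC(=O)Oc1c(OC)cc(cc1OC)C1O[C@H](c2cc(OC)c(OC)c(OC)c2)[C@@H](O1)/C=C/COC(C)=O | intermediate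
15 | [(2R,3S,4R,5S)-2-(4-acetoxy-3,5-dimethoxyphenyl)-4-formyl-5-(3,4,5-trimethoxyphenyl)oxolan-3-yl]methyl acetate (2,3-trans, 3,4-trans, 4,5-cis) | COc1cc([C@@H]2O[C@H](c3cc(OC)c(OC)c(OC)c3)[C@H](C=O)[C@H]2COC(C)=O)cc(OC)c1OC(C)=O | intermediate
16 | [(2R,3S,4R,5R)-2-(4-acetoxy-3,5-dimethoxyphenyl)-4-formyl-5-(3,4,5-trimethoxyphenyl)oxolan-3-yl]methyl acetate (all-trans) | COc1cc([C@@H]2O[C@@H](c3cc(OC)c(OC)c(OC)c3)[C@H](C=O)[C@H]2COC(C)=O)cc(OC)c1OC(C)=O | intermediate
17 | [(2R,3S,4S,5R)-2-(4-hydroxy-3,5-dimethoxyphenyl)-5-(3,4,5-trimethoxyphenyl)oxolane-3,4-diyl]dimethanol (all-trans) | COc1cc([C@@H]2O[C@@H](c3cc(OC)c(OC)c(OC)c3)[C@H](CO)[C@H]2CO)cc(OC)c1O | target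

## Step count and risks

Total step count: 8. Longest linear sequence: 7 steps (1 → 4 → 5 → 6 → 11 → 13 → 16 → 17). Step 4 is the one-step branch from 5.

The three steps most likely to fail:

Step 7 (the proposed new step). The ways it can fail are:
- a 1,2-hydride shift at the cationic stage, giving an oxan-3-one instead of ring contraction;
- trapping of the cation by the allylic acetate;
- pinacol rearrangement of the benzylic diol before the acetal forms;
- Friedel–Crafts closure of the opened benzylic cation onto an aryl ring during the warm equilibration;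
- partial loss of the C3 configuration if an oxonia-Cope/aldol manifold competes through a non-chair geometry.

The fallback uses only known chemistry, sets out from 12, 7 and 6 and comes back at 16. Cross-metathesis of commercial allylboronic acid pinacol ester with 12 (second-generation Hoveyda–Grubbs catalyst RuCl2(=CH-C6H4-2-OiPr)(H2IMes)) gives (E)-4-(4,4,5,5-tetramethyl-1,3,2-dioxaborolan-2-yl)but-2-en-1-yl acetate F3. Chiral-phosphoric-acid-catalysed allylboration of 7 with F3 (the TRIP enantiomer that delivers the R carbinol, toluene, −30 °C) gives the anti homoallylic alcohol (2S)-2-[(R)-(4-acetoxy-3,5-dimethoxyphenyl)(hydroxy)methyl]but-3-en-1-yl acetate F4; this fixes C2 and C3 of the oxolane trans. Aldehyde-selective Wacker oxidation of the vinyl group (PdCl2(PhCN)2, CuCl2, AgNO2, O2, tBuOH–MeNO2) gives the lactol [(2R,3S)-2-(4-acetoxy-3,5-dimethoxyphenyl)-5-hydroxyoxolan-3-yl]methyl acetate F5. Aldol condensation of F5 with 6 (Bn2NH·CF3CO2H, toluene, 60 °C) gives the hydroxy enal (2S,3E)-2-[(R)-(4-acetoxy-3,5-dimethoxyphenyl)(hydroxy)methyl]-3-formyl-4-(3,4,5-trimethoxyphenyl)but-3-en-1-yl acetate F6. Camphorsulfonic acid in CH2Cl2 then closes the oxolane by addition of the hydroxyl to the trimethoxybenzylic alkene terminus, under thermodynamic control, to give all-trans 16.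

Step 6. The free allylic diol can slow the ruthenium catalyst, and any Z isomer would carry the wrong C3 configuration into step 7. The fallback sets out from 11 and 7 and comes back at 14, so the metathesis is run on the acetal and not on the diol. Acetalisation of 11 with 7 (camphorsulfonic acid, MgSO4, CH2Cl2, 23 °C) gives (4S,5R)-2-(4-acetoxy-3,5-dimethoxyphenyl)-4-ethenyl-5-(3,4,5-trimethoxyphenyl)-1,3-dioxolane F2. Cross-metathesis of F2 with 12 under the step 6 catalyst gives 14, which is isolated, freed of Z isomer by chromatography and then treated with BF3·OEt2 as in step 7.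

Step 5. The borylallylborane 9 must be the E isomer, a second allylboration by 10 must be suppressed, and the electron-rich aldehyde may give lower selectivity. The fallback sets out from 6 and comes back at 11. Iridium-catalysed transfer-hydrogenative anti-(benzoyloxy)allylation of 6 with 3,3-bis(benzoyloxy)prop-1-ene is used ([Ir(cod)Cl]2, the SEGPHOS enantiomer that gives the 1R,2S product, 4-chloro-3-nitrobenzoic acid, K3PO4, iPrOH, THF, 60 °C). It gives (1R,2S)-1-hydroxy-1-(3,4,5-trimethoxyphenyl)but-3-en-2-yl benzoate F1, and methanolysis (K2CO3, MeOH, 0 °C) gives 11.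

Further compounds
F1 | step 5 | (1R,2S)-1-hydroxy-1-(3,4,5-trimethoxyphenyl)but-3-en-2-yl benzoate | O[C@H](c1cc(OC)c(OC)c(OC)c1)[C@@H](OC(=O)c1ccccc1)C=C
F2 | step 6 | (4S,5R)-2-(4-acetoxy-3,5-dimethoxyphenyl)-4-ethenyl-5-(3,4,5-trimethoxyphenyl)-1,3-dioxolane | CC(=O)Oc1c(OC)cc(cc1OC)C1O[C@H](c2cc(OC)c(OC)c(OC)c2)[C@@H](O1)C=C
F3 | step 7 | (E)-4-(4,4,5,5-tetramethyl-1,3,2-dioxaborolan-2-yl)but-2-en-1-yl acetate | CC(=O)OC/C=C/CB1OC(C)(C)C(C)(C)O1
F4 | step 7 | (2S)-2-[(R)-(4-acetoxy-3,5-dimethoxyphenyl)(hydroxy)methyl]but-3-en-1-yl acetate | COc1cc(cc(OC)c1OC(C)=O)[C@H](O)[C@@H](C=C)COC(C)=O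
F5 | step 7 | [(2R,3S)-2-(4-acetoxy-3,5-dimethoxyphenyl)-5-hydroxyoxolan-3-yl]methyl acetate | COc1cc(cc(OC)c1OC(C)=O)[C@@H]1OC(O)C[C@H]1COC(C)=O
F6 | step 7 | (2S,3E)-2-[(R)-(4-acetoxy-3,5-dimethoxyphenyl)(hydroxy)methyl]-3-formyl-4-(3,4,5-trimethoxyphenyl)but-3-en-1-yl acetate | COc1cc(cc(OC)c1OC(C)=O)[C@H](O)[C@@H](/C(C=O)=C\c1cc(OC)c(OC)c(OC)c1)COC(C)=O
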